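If every bit of substrate that reacted stood as target, the last gamma reading would leave 70.6% of the charged substrate. That leftover is what we carry forward.

in all of them: free catalyst 1.1 mM

|  | substrate | reagent | temperature | remark | time |
|---|---|---|---|---|---|
| gamma | 0.50 M | 1.2 M | 70 °C | run made earlier |  |
| midnight | 1.0 M | 1.20 M | 70 °C |  | 3.0 h |
| spring | 1.0 M | 1.20 M |  | at 70 °C until 2.0 h, from then on at 110 °C | 3.0 h |
| dawn | 1.0 M | 1.20 M | 90 °C |  | 3.0 h |
| noon | 1.0 M | 1.20 M | 110 °C |  | 3.0 h |

gamma run (percent of the substrate charged)

| time / min | target / % |
|---|---|
| 5.00 | 4.1 |
| 15.0 | 10.9 |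
| 25.0 | 16.2 |
| 40.0 | 24.8 |
| 50.0 | 29.4 |

(readings scatter by 0.5 percentage points)

- on the list of suspects stand: catalyst intermediate D -> free catalyst + target; reagent + catalyst intermediate B <-> catalyst intermediate C; catalyst intermediate A <-> catalyst intermediate B; substrate + free catalyst <-> catalyst intermediate A; target <-> isomer of the product; catalyst intermediate C -> catalyst intermediate D
- the earlier runs do not show what temperature does; that part of a forecast is a guess

- which flask leads in amount of target, in percent of the substrate charged ("all alike" within 1.5 percentage points) (midnight / spring / dawn / noon / all alike)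
- how much target is there at the end, in percent of the substrate charged: midnight
- how much target is there at the end, in percent of the substrate charged: spring
- how much target is there at the end, in percent of the substrate charged: dawn
- how much target is there at the end, in percent of the substrate charged: noon

Substrate is the limiting reagent in midnight, at 1.0 M against 1.20 M of reagent. We take the gamma leftover as a pseudo-first-order decay and assume it does not depend on the charge of substrate, although gamma held 0.50 M and midnight holds 1.0 M.

    lifetime = reading time ÷ (minus the logarithm of the leftover) = 144 min

This is the substrate lifetime, the time in which the substrate left falls by a factor e at 70 °C. It gives a ladder of times, from the shortest to the longest: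

    gamma readings end: 50.0 min
    half-life, lifetime × ln(2): 99.6 min
    lifetime: 144 min
    asked time: 180 min

The gamma readings stop before the half-life, and the asked time lies beyond the lifetime, so midnight runs into time that gamma never read. On our reckoning, midnight turns over

    71.4% of its substrate by 3.0 h.

That figure is conversion, not target. Target is conversion less whatever passes on to the isomer of the product, a step on the list of suspects on which we put no time. Nor does gamma show what heat does, so the lifetime serves 70 °C and nothing hotter.

The forecast names dawn as the leader, with midnight at 59% (48% to 71%), spring at 78% (60% to 93%), dawn at 80% (65% to 93%) and noon at 68% (42% to 92%). Its figure for midnight is target, and it stands below our conversion. On heat it says: “Dawn and spring are close, and dawn narrowly leads.”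

The flask that leads is midnight, with 48.8% of target, ahead of noon at 31.7%, spring at 31.6% and dawn at 23.7%.

    catalyst intermediate D → free catalyst + target (k = 2.70 /s, Ea = 94.0 kJ/mol)
    reagent + catalyst intermediate B ⇌ catalyst intermediate C (K = 4.00 /M, k = 3.80 /M/s, Ea = 56.0 kJ/mol, ΔH = −20.0 kJ/mol)
    catalyst intermediate A ⇌ catalyst intermediate B (K = 16.0, k = 1.30 /s, Ea = 72.0 kJ/mol, ΔH = −54.0 kJ/mol)
    substrate + free catalyst ⇌ catalyst intermediate A (K = 1.00 /M, k = 0.760 /M/s, Ea = 52.0 kJ/mol, ΔH = −27.0 kJ/mol)
    target ⇌ isomer of the product (K = 3.50, k = 4.90 × 10⁻⁴ /s, Ea = 99.0 kJ/mol, ΔH = −28.0 kJ/mol)
    catalyst intermediate C → catalyst intermediate D (k = 28.0 /s, Ea = 89.0 kJ/mol)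
    (constants at 90 °C)

In midnight at 3.00 h, the conversion of substrate is 72.7% against the 71.4% reckoned from the lifetime, and the isomer of the product holds 23.9% of the charge. Spring stays at 70 °C until 2.0 h, and the half-life from the same lifetime is 1.66 h. Spring has converted half of its substrate at 1.77 h, before its temperature changes.

All runs were generated by integration with constants of no real substance; scatter was added.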